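The J left over in the south run, 27.3% of its charge and hardly falling by 8.00 min, shows you first what the flask below can't do: that run stopped after using 1.65 J per X charged.

| flask | J | X | remark | time |
|---|---|---|---|---|
| north-east | 0.049 M (in portions, 4) | 0.0882 M | run made earlier; portions every 8.0 s |  |
| south | 0.20 M (in portions, 4) | 0.0882 M | run made earlier; portions every 8.0 s |  |
| north | 0.098 M (in portions, 4) | 0.18 M | run made earlier; portions every 8.0 s |  |
| flask | 0.098 M (in portions, 4) | 0.0882 M | the portions of J follow each other after 8.0 s, the first at the start | 12 min |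

| run | time / min | Z / % | J / % |
|---|---|---|---|
| north-east | 0.500 | 3.1 | 77.5 |
| north-east | 1.00 | 12.2 | 49.7 |
| north-east | 2.00 | 29.4 | 23.0 |
| north-east | 4.00 | 50.3 | 6.7 |
| north-east | 8.00 | 59.8 | 0.7 |
| south | 1.33 | 7.9 | 46.3 |
| south | 3.00 | 11.7 | 32.5 |
| south | 4.00 | 12.7 | 29.9 |
| south | 6.00 | 13.9 | 27.8 |
| south | 8.00 | 13.9 | 27.3 |
| north | 0.667 | 9.4 | 43.8 |
| north | 2.00 | 36.7 | 5.6 |
| north | 3.00 | 46.9 | 2.0 |
| north | 5.00 | 53.1 | 0.4 |
| north | 8.00 | 54.5 | 0 |

(standard deviation of a reading: 0.3 percentage points)

* amount of Z in percent of the J charged, at 80 s, 4.0 min, 8.0 min and 12 min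

- a reading or a percentage of Z counts all its forms, free or not

This flask charges 1.11 J per X, less than the south run used, so I expect J to go to its end here, as the limiting reagent.

What then matters is how J divides at the end. Call N the J gone but not found as Z, per J found as Z, which the north-east run reads as 0.661. Suppose the loss takes a second J while closing to Z takes one. N then follows the mean J over the curve, and as a rough step I take that mean to scale with the charge at equal X, although the curve does not keep its shape: X is used along the way, and at 8.00 min the south run still reads J at 27.3% where the north-east run reads 0.7%. This flask shares the north-east X, which gives N = 1.32 and an end value of Z = 1/(1+N) = 43.1%, my figure for 12 min.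

Is one number enough? The north run, with this flask's J but more X, reads 0.835, less than 1.32, so X belongs in N and I carry N at equal X only. The south run reads 4.23 where scaling gives 2.70, so my figure may stand high.

The forecast gives 18%, 42%, 49% and 52%, reasoning that “at low J nearly all of it closes”; its last value stands for N = 0.923.

The flask gives 13.9%, 32.3%, 39.9% and 42.5%.

    D → Z (k = 0.0180 s⁻¹)
    G ⇌ Z, rate k2*(cs2 - [Z]) while solid is left; crystals form when [Z] > cs2 (solubility = 16.0 mM, k = 0.150 s⁻¹)
    J + X → D (k = 0.160 M⁻¹ s⁻¹)
    J + D → E (k = 0.350 M⁻¹ s⁻¹)
    Z ⇌ L (K = 0.120, k = 0.0150 s⁻¹)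

In this flask at 12.0 min, Z at 42.5% and J at 1.94% give N = 1.31, beside the 1.32 carried over. The passing of J + D into E ran early, with J at 59.3% and D at 9.72% at 0.400 min, and the midpoint of its turnover up to 12 min came at 1.05 min, sooner than the 1.95 min of D closing to Z. At 12.0 min this flask held E at 53.2%, each counted as two J, with X at 21% of its own charge.

The earlier runs and the new flask come from a simulation with constants of no real substance; scatter was added.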